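**Retrosynthetic overview**

1. The strategy rests on ring A: C5 (OH), C6 (OMe) and C7 (OMe) carry adjacent oxygens, C8 carries hydrogen, and C8a–C4a is the enol-ether edge shared with ring C. This is the pattern that the carbonyl carbon, the two methoxy carbons and the CH carbon of a 2,3-dimethoxycyclobutenone deliver when fused onto a cyclic enol ether.
2. Key disconnection: C8–C8a (Stille coupling) and C4a–C5 (six-electron electrocyclisation of a dienylketene) lead back to a 6-stannyl-3,4-dimethoxy-2-aryl-dihydropyran and 4-chloro-2,3-dimethoxycyclobutenone (from dimethyl squarate). The C4 methoxy group is oxidised to the ketone afterwards.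
3. Ring C: BINOL–Ti hetero-Diels–Alder reaction of the ring B aldehyde with Danishefsky's diene (sets C2), enolate hydroxylation anti to the aryl group (sets C3), Luche reduction, double O-methylation, lithiation/stannylation.
4. Ring B: methoxyhydroquinone, silylated, brominated para to the methoxy group and formylated.
5. Order of rings: ring B is bought, ring C is closed by the hetero-Diels–Alder reaction, ring A is formed last in the key step.

Key step: step 11

**Remarks and assumptions**

- Ar = 4-methoxy-2,5-bis(triisopropylsilyloxy)phenyl. Flavonoid numbering is used in the text: pyran C6 of the glycal is the future C8a, pyran C5 the future C4a.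
- The C4 oxygen is carried as a methyl ether, not a silyl ether: Si–CH3 groups are metalated by t-BuLi and an alkyl silyl ether cannot be cleaved by fluoride ahead of the aryl silyl ethers, whereas the benzylic methyl ether is turned into the ketone in one oxidation.
- The C4 configuration is of no consequence (C4 becomes the carbonyl); the (4R) isomer drawn is the one expected from pseudo-axial hydride delivery.
- Assumption: (S)-BINOL is taken to deliver the (S)-pyranone, in line with the facial sense of BINOL–Ti additions to aryl aldehydes; should the sense be the opposite, (R)-BINOL is used and nothing else changes.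

**Route**

Step 1
Reactants: 1 methoxyhydroquinone
Product: 2 2-methoxy-1,4-bis(triisopropylsilyloxy)benzene
Conditions: iPr3SiCl (2.4 equiv), imidazole (5 equiv), DMF, 40 °C, argon
Reagents that add atoms: triisopropylsilyl chloride, CC(C)[Si](Cl)(C(C)C)C(C)C
Why: Imidazole-promoted O-silylation of both phenols should give bulky aryl silyl ethers that withstand the organolithium, hydride and oxidation steps ahead and shield the ring B hydrogens from later metalation.

Step 2
Reactants: 2 2-methoxy-1,4-bis(triisopropylsilyloxy)benzene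
Product: 3 1-bromo-4-methoxy-2,5-bis(triisopropylsilyloxy)benzene
Conditions: NBS (1.05 equiv), MeCN, 0 °C to rt
Reagents that add atoms: N-bromosuccinimide, O=C1CCC(=O)N1Br
Why: Electrophilic aromatic bromination should go to the one position that is para to the methoxy group and ortho to a silyloxy group, the other free positions being either flanked by two oxygens or activated by one silyloxy group only.

Step 3
Reactants: 3 1-bromo-4-methoxy-2,5-bis(triisopropylsilyloxy)benzene
Product: 6 4-methoxy-2,5-bis(triisopropylsilyloxy)benzaldehyde, via aryllithium 4 (not isolated), via lithium hemiaminal alkoxide 5 (not isolated)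
Conditions: n-BuLi (1.05 equiv), THF, −78 °C; DMF, −78 to 0 °C; H2O
Reagents that add atoms: N,N-dimethylformamide, CN(C)C=O
Why: Bromine–lithium exchange followed by Bouveault formylation with DMF should give the aldehyde, the ortho-silyloxy aryllithium being trapped at −78 °C before any oxygen-to-carbon silyl shift.

Step 4
Reactants: 6 4-methoxy-2,5-bis(triisopropylsilyloxy)benzaldehyde; 7 Danishefsky's diene, (E)-1-methoxy-3-(trimethylsilyloxy)buta-1,3-diene
Product: 9 (S)-2-Ar-2,3-dihydro-4H-pyran-4-one, via Mukaiyama aldol adduct 8 (not isolated)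
Conditions: (S)-BINOL (20 mol%), Ti(OiPr)4 (10 mol%), 4 Å MS, Et2O, −20 °C; then CF3CO2H, CH2Cl2, 0 °C
Reagents that add atoms: none
Why: A BINOL–Ti(OiPr)4-catalysed Mukaiyama aldol addition of the silyloxydiene to the aldehyde followed by acid-induced cyclisation with loss of methanol (two-stage hetero-Diels–Alder reaction) should give the dihydropyranone, the chiral titanium complex selecting the aldehyde face and so setting C2 as (S).

Step 5
Reactants: 9 (S)-2-Ar-2,3-dihydro-4H-pyran-4-one
Product: 11 (2R,3R)-3-hydroxy-2-Ar-2,3-dihydro-4H-pyran-4-one, via sodium enolate 10 (not isolated)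
Conditions: NaN(SiMe3)2 (1.1 equiv), THF, −78 °C; 3-phenyl-2-(phenylsulfonyl)oxaziridine (1.3 equiv), −78 °C; AcOH
Reagents that add atoms: 3-phenyl-2-(phenylsulfonyl)oxaziridine, O=S(=O)(c1ccccc1)N1OC1c1ccccc1
Why: Davis hydroxylation of the kinetic enolate (C3 is the only enolisable position) should give the α-hydroxy ketone, the nearly flat enolate ring being attacked at C3 from the face opposite the C2 aryl group, which sets the 2,3-trans relation (3R).

Step 6
Reactants: 11 (2R,3R)-3-hydroxy-2-Ar-2,3-dihydro-4H-pyran-4-one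
Product: 12 (2R,3S,4R)-2-Ar-3,4-dihydro-2H-pyran-3,4-diol
Conditions: NaBH4, CeCl3·7H2O, MeOH, −78 °C
Reagents that add atoms: none
Why: Luche 1,2-reduction of the enone carbonyl with pseudo-axial hydride delivery should give the 3,4-trans diol, the C4 configuration being without consequence for the target.

Step 7
Reactants: 12 (2R,3S,4R)-2-Ar-3,4-dihydro-2H-pyran-3,4-diol
Product: 13 (2R,3S,4R)-3,4-dimethoxy-2-Ar-3,4-dihydro-2H-pyran
Conditions: NaH (2.5 equiv), MeI (4 equiv), THF, 0 °C to rt
Reagents that add atoms: iodomethane, CI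
Why: Williamson etherification of both alkoxides should install the C3 methoxy group of the target and mask C4–OH as an organolithium-stable ether that is later oxidised to the ketone.

Step 8
Reactants: 13 (2R,3S,4R)-3,4-dimethoxy-2-Ar-3,4-dihydro-2H-pyran
Product: 15 tributyl[(2R,3S,4R)-3,4-dimethoxy-2-Ar-3,4-dihydro-2H-pyran-6-yl]stannane, via 6-lithio glycal 14 (not isolated)
Conditions: t-BuLi (2.5 equiv), THF, −78 to −20 °C; Bu3SnCl, −78 °C to rt
Reagents that add atoms: tributyltin chloride, CCCC[Sn](Cl)(CCCC)CCCC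
Why: Kinetic α-lithiation of the cyclic enol ether (C1 lithiation of a glycal) and trapping with Bu3SnCl should give the stannane, since the vinylic hydrogen next to the ring oxygen is the most accessible acidic site while the benzylic C2–H is tertiary and flanked by the silyloxyaryl and methoxy groups, and no stereocenter is touched.

Step 9
Reactants: 16 dimethyl squarate
Product: 17 (±)-4-hydroxy-2,3-dimethoxycyclobut-2-en-1-one
Conditions: LiAlH(OtBu)3 (1.05 equiv), THF, −78 °C; pH 7 buffer, 0 °C
Reagents that add atoms: none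
Why: Chemoselective 1,2-reduction of one squarate carbonyl by the hindered hydride should stop at the hydroxy enone, a vinylogous ester that is not reduced further at −78 °C; the new center is racemic and is lost later.

Step 10
Reactants: 17 (±)-4-hydroxy-2,3-dimethoxycyclobut-2-en-1-one
Product: 18 (±)-4-chloro-2,3-dimethoxycyclobut-2-en-1-one
Conditions: SOCl2 (1.1 equiv), pyridine (1.2 equiv), CH2Cl2, −20 to 0 °C; used at once
Reagents that add atoms: thionyl chloride, O=S(Cl)Cl
Why: Chlorination through the chlorosulfite should replace the hydroxyl at the activated carbon α to the carbonyl, pyridine taking up HCl so that acid-induced loss of methanol to the cyclobutenedione is suppressed.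

Step 11
Reactants: 15 tributyl[(2R,3S,4R)-3,4-dimethoxy-2-Ar-3,4-dihydro-2H-pyran-6-yl]stannane; 18 (±)-4-chloro-2,3-dimethoxycyclobut-2-en-1-one
Product: 22 (2R,3S,4R)-3,4,6,7-tetramethoxy-2-Ar-chroman-5-ol, via 4-pyranylcyclobutenone 19 (not isolated), via dienylketene 20 (not isolated), via cyclohexadienone 21 (not isolated)
Conditions: 18 (1.3 equiv), PdCl2(PhCN)2 (5 mol%), tri(2-furyl)phosphine (10 mol%), dioxane, 50 °C, then 90 °C
Reagents that add atoms: none
Why: Zerovalent palladium, formed from PdCl2(PhCN)2 and tri(2-furyl)phosphine by the stannane, inserts into the allylic C–Cl bond of 18, the α-alkoxyalkenyl stannane 15 transmetalates and reductive elimination at the hydrogen-bearing carbon forms C8–C8a in 19; reversible conrotatory four-electron opening of 19 gives dienylketene 20, whose thermal disrotatory six-electron electrocyclisation joins the ketene carbon to C4a (ring A, six-membered, bond C4a–C5), and tautomerisation of 21 gives the phenol. The closest known reaction type is the palladium-catalysed coupling of 4-chlorocyclobutenones with alkenylstannanes followed by thermal benzannulation to phenols. No stereocenter is formed: C2, C3 and C4 come unchanged from 15, and the transient centers of 19 and 21 end as aromatic carbons. The step needs coupling at the chlorine-bearing terminus of the oxocyclobutenyl palladium intermediate and not at the methoxy-bearing one; the former is the less hindered carbon and the only one whose product keeps the 3-methoxy enone conjugation. Ring opening is reversible, so only the isomer with the pyranyl group turned toward the ketene carbon goes on, and the ketene carbonyl, the two methoxy carbons and the CH carbon map onto C5, C6, C7 and C8 by connectivity.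

Step 12
Reactants: 22 (2R,3S,4R)-3,4,6,7-tetramethoxy-2-Ar-chroman-5-ol
Product: 23 (2R,3R)-5-hydroxy-3,6,7-trimethoxy-2-Ar-chroman-4-one
Conditions: DDQ (1.2 equiv), CH2Cl2/MeCN/pH 7 phosphate buffer, 0 °C
Reagents that add atoms: water, O
Why: DDQ oxidation of an electron-rich benzylic ether should abstract hydride from C4–H (activated by the ortho hydroxyl, the ortho ring oxygen and the para methoxy group) to give an oxocarbenium ion that water converts through the hemiketal into the hydrogen-bonded 5-hydroxy ketone, which is deactivated towards further oxidation, with C2 and C3 untouched.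

Step 13
Reactants: 23 (2R,3R)-5-hydroxy-3,6,7-trimethoxy-2-Ar-chroman-4-one
Product: 24 (2R,3R)-2-(2,5-dihydroxy-4-methoxyphenyl)-5-hydroxy-3,6,7-trimethoxychroman-4-one (CNP0257825.1)
Conditions: Bu4NF/AcOH (1:1, 3 equiv), THF, 0 °C, argon
Reagents that add atoms: none
Why: Fluoride-induced cleavage of the two aryl silyl ethers should free ring B, the acetic acid buffer keeping the 3-methoxyflavanone away from base, which would open ring C by retro-oxa-Michael reaction and scramble C2 and C3.

**Compound list**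

1 | methoxyhydroquinone (2-methoxybenzene-1,4-diol) | COc1cc(O)ccc1O | starting material
2 | 2-methoxy-1,4-bis(triisopropylsilyloxy)benzene | COc1cc(O[Si](C(C)C)(C(C)C)C(C)C)ccc1O[Si](C(C)C)(C(C)C)C(C)C | intermediate
3 | 1-bromo-4-methoxy-2,5-bis(triisopropylsilyloxy)benzene | COc1cc(O[Si](C(C)C)(C(C)C)C(C)C)c(Br)cc1O[Si](C(C)C)(C(C)C)C(C)C | intermediate
4 | [4-methoxy-2,5-bis(triisopropylsilyloxy)phenyl]lithium | COc1cc(O[Si](C(C)C)(C(C)C)C(C)C)c([Li])cc1O[Si](C(C)C)(C(C)C)C(C)C | intermediate (not isolated)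
5 | lithium (dimethylamino)[4-methoxy-2,5-bis(triisopropylsilyloxy)phenyl]methanolate | COc1cc(O[Si](C(C)C)(C(C)C)C(C)C)c(C([O-])N(C)C)cc1O[Si](C(C)C)(C(C)C)C(C)C.[Li+] | intermediate (not isolated)
6 | 4-methoxy-2,5-bis(triisopropylsilyloxy)benzaldehyde | COc1cc(O[Si](C(C)C)(C(C)C)C(C)C)c(C=O)cc1O[Si](C(C)C)(C(C)C)C(C)C | intermediate
7 | Danishefsky's diene, (E)-1-methoxy-3-(trimethylsilyloxy)buta-1,3-diene | CO/C=C/C(=C)O[Si](C)(C)C | starting material
8 | (S,E)-1-methoxy-5-Ar-5-(trimethylsilyloxy)pent-1-en-3-one | COc1cc(O[Si](C(C)C)(C(C)C)C(C)C)c([C@@H](O[Si](C)(C)C)CC(=O)/C=C/OC)cc1O[Si](C(C)C)(C(C)C)C(C)C | intermediate (not isolated)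
9 | (S)-2-Ar-2,3-dihydro-4H-pyran-4-one | COc1cc(O[Si](C(C)C)(C(C)C)C(C)C)c([C@H]2OC=CC(=O)C2)cc1O[Si](C(C)C)(C(C)C)C(C)C | intermediate
10 | sodium enolate of 9, sodium (S)-2-Ar-2H-pyran-4-olate | [Na+].COc1cc(O[Si](C(C)C)(C(C)C)C(C)C)c([C@H]2OC=CC([O-])=C2)cc1O[Si](C(C)C)(C(C)C)C(C)C | intermediate (not isolated)
11 | (2R,3R)-3-hydroxy-2-Ar-2,3-dihydro-4H-pyran-4-one (2,3-trans) | COc1cc(O[Si](C(C)C)(C(C)C)C(C)C)c([C@H]2OC=CC(=O)[C@@H]2O)cc1O[Si](C(C)C)(C(C)C)C(C)C | intermediate
12 | (2R,3S,4R)-2-Ar-3,4-dihydro-2H-pyran-3,4-diol (2,3-trans-3,4-trans) | COc1cc(O[Si](C(C)C)(C(C)C)C(C)C)c([C@H]2OC=C[C@@H](O)[C@@H]2O)cc1O[Si](C(C)C)(C(C)C)C(C)C | intermediate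
13 | (2R,3S,4R)-3,4-dimethoxy-2-Ar-3,4-dihydro-2H-pyran | COc1cc(O[Si](C(C)C)(C(C)C)C(C)C)c([C@H]2OC=C[C@@H](OC)[C@@H]2OC)cc1O[Si](C(C)C)(C(C)C)C(C)C | intermediate
14 | [(2R,3S,4R)-3,4-dimethoxy-2-Ar-3,4-dihydro-2H-pyran-6-yl]lithium | COc1cc(O[Si](C(C)C)(C(C)C)C(C)C)c([C@H]2OC([Li])=C[C@@H](OC)[C@@H]2OC)cc1O[Si](C(C)C)(C(C)C)C(C)C | intermediate (not isolated)
15 | tributyl[(2R,3S,4R)-3,4-dimethoxy-2-Ar-3,4-dihydro-2H-pyran-6-yl]stannane | COc1cc(O[Si](C(C)C)(C(C)C)C(C)C)c([C@H]2OC([Sn](CCCC)(CCCC)CCCC)=C[C@@H](OC)[C@@H]2OC)cc1O[Si](C(C)C)(C(C)C)C(C)C | intermediate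
16 | dimethyl squarate (3,4-dimethoxycyclobut-3-ene-1,2-dione) | COC1=C(OC)C(=O)C1=O | starting material
17 | (±)-4-hydroxy-2,3-dimethoxycyclobut-2-en-1-one | COC1=C(OC)C(O)C1=O | intermediate
18 | (±)-4-chloro-2,3-dimethoxycyclobut-2-en-1-one | COC1=C(OC)C(Cl)C1=O | intermediate
19 | 4-[(2R,3S,4R)-3,4-dimethoxy-2-Ar-3,4-dihydro-2H-pyran-6-yl]-2,3-dimethoxycyclobut-2-en-1-one (epimers at the cyclobutenone CH) | COc1cc(O[Si](C(C)C)(C(C)C)C(C)C)c([C@H]2OC(C3C(=O)C(OC)=C3OC)=C[C@@H](OC)[C@@H]2OC)cc1O[Si](C(C)C)(C(C)C)C(C)C | intermediate (not isolated)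
20 | 2,3-dimethoxy-4-[(2R,3S,4R)-3,4-dimethoxy-2-Ar-3,4-dihydro-2H-pyran-6-yl]buta-1,3-dien-1-one, pyranyl group cis to the ketene carbon | COc1cc(O[Si](C(C)C)(C(C)C)C(C)C)c([C@H]2OC(/C=C(/OC)C(OC)=C=O)=C[C@@H](OC)[C@@H]2OC)cc1O[Si](C(C)C)(C(C)C)C(C)C | intermediate (not isolated)
21 | (2R,3S,4R)-3,4,6,7-tetramethoxy-2-Ar-2,3,4,4a-tetrahydro-5H-chromen-5-one (4a-H keto tautomer of 22) | COc1cc(O[Si](C(C)C)(C(C)C)C(C)C)c([C@H]2OC3=CC(OC)=C(OC)C(=O)C3[C@@H](OC)[C@@H]2OC)cc1O[Si](C(C)C)(C(C)C)C(C)C | intermediate (not isolated)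
22 | (2R,3S,4R)-3,4,6,7-tetramethoxy-2-Ar-chroman-5-ol | COc1cc(O[Si](C(C)C)(C(C)C)C(C)C)c([C@H]2Oc3cc(OC)c(OC)c(O)c3[C@@H](OC)[C@@H]2OC)cc1O[Si](C(C)C)(C(C)C)C(C)C | intermediate
23 | (2R,3R)-5-hydroxy-3,6,7-trimethoxy-2-Ar-chroman-4-one | COc1cc(O[Si](C(C)C)(C(C)C)C(C)C)c([C@H]2Oc3cc(OC)c(OC)c(O)c3C(=O)[C@@H]2OC)cc1O[Si](C(C)C)(C(C)C)C(C)C | intermediate
24 | (2R,3R)-2-(2,5-dihydroxy-4-methoxyphenyl)-5-hydroxy-3,6,7-trimethoxychroman-4-one | COc1cc(O)c([C@H]2Oc3cc(OC)c(OC)c(O)c3C(=O)[C@@H]2OC)cc1O | target

**Step count**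

Total: 13 steps. Longest linear sequence: 11 steps (steps 1–8 and 11–13); the cyclobutenone branch is steps 9–10.

**Steps most likely to fail and fallbacks**

Step 11 (key step). The chloride 18 may ionise and be dealkylated by its own chloride ion to the cyclobutenedione before palladium inserts. HCl released in that way may protodestannylate 15. Coupling may also take place partly at the methoxy-bearing allyl terminus. The fallback sets out from 17 and 15 and also bypasses step 10. 17 is acetylated (Ac2O, pyridine, cat. DMAP, CH2Cl2, 0 °C) to (±)-4-acetoxy-2,3-dimethoxycyclobut-2-en-1-one F1, which carries no nucleophilic counter-ion and cannot release HCl. F1 and 15 are then joined as an allylic acetate with an alkenylstannane (Pd2(dba)3, tri(2-furyl)phosphine, DMF, rt to 50 °C): zerovalent palladium ionises the allylic C–O bond to the same oxocyclobutenyl palladium intermediate and gives 19. Heating to 90 °C takes 19 through 20 and 21, and the route is rejoined at 22.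

Step 8. Metalation may occur at the benzylic C2–H (followed by β-elimination of the C3 methoxide) or on ring B at the hydrogen between the two oxygens, in competition with the vinylic position. The fallback sets out from 13 and avoids alkyllithium deprotonation of a C–H bond of low acidity. Acid-catalysed addition of thiophenol to the enol ether (PhSH, cat. PPh3·HBr, CH2Cl2) gives (2R,3S,4R)-3,4-dimethoxy-2-Ar-6-(phenylthio)tetrahydro-2H-pyran F2. Oxidation (mCPBA, NaHCO3, CH2Cl2, 0 °C) gives the sulfone (2R,3S,4R)-3,4-dimethoxy-2-Ar-6-(phenylsulfonyl)tetrahydro-2H-pyran F3. LiN(iPr)2 (THF, −78 °C) removes only the acidic α-sulfonyl hydrogen, and Bu3SnCl gives tributyl[(2R,3S,4R)-3,4-dimethoxy-2-Ar-6-(phenylsulfonyl)tetrahydro-2H-pyran-6-yl]stannane F4. Elimination of benzenesulfinic acid (iPr2NEt, toluene, 80 °C) returns to the route at 15.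

Step 12. Hydride abstraction may also occur at C2–H, the intermediate ortho-quinone methide may shift a hydrogen from C3 to give a chromene that is oxidised further, or the free phenol may be oxidised. The fallback sets out from 22 and separates deprotection from oxidation. Solvolysis of the ionisable benzylic methyl ether (pyridinium p-toluenesulfonate, THF/H2O, high dilution, rt) gives (2R,3S)-3,6,7-trimethoxy-2-Ar-chroman-4,5-diol F5 as a mixture of C4 epimers. MnO2 (CH2Cl2, rt) then oxidises the ortho-hydroxybenzylic alcohol without a cationic intermediate and returns to the route at 23.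

**Further compounds**

F1 | step 11 | (±)-4-acetoxy-2,3-dimethoxycyclobut-2-en-1-one | COC1=C(OC)C(OC(C)=O)C1=O
F2 | step 8 | (2R,3S,4R)-3,4-dimethoxy-2-Ar-6-(phenylthio)tetrahydro-2H-pyran (C6 epimers) | COc1cc(O[Si](C(C)C)(C(C)C)C(C)C)c([C@H]2OC(Sc3ccccc3)C[C@@H](OC)[C@@H]2OC)cc1O[Si](C(C)C)(C(C)C)C(C)C
F3 | step 8 | (2R,3S,4R)-3,4-dimethoxy-2-Ar-6-(phenylsulfonyl)tetrahydro-2H-pyran (C6 epimers) | COc1cc(O[Si](C(C)C)(C(C)C)C(C)C)c([C@H]2OC(S(=O)(=O)c3ccccc3)C[C@@H](OC)[C@@H]2OC)cc1O[Si](C(C)C)(C(C)C)C(C)C
F4 | step 8 | tributyl[(2R,3S,4R)-3,4-dimethoxy-2-Ar-6-(phenylsulfonyl)tetrahydro-2H-pyran-6-yl]stannane (C6 epimers) | COc1cc(O[Si](C(C)C)(C(C)C)C(C)C)c([C@H]2OC([Sn](CCCC)(CCCC)CCCC)(S(=O)(=O)c3ccccc3)C[C@@H](OC)[C@@H]2OC)cc1O[Si](C(C)C)(C(C)C)C(C)C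
F5 | step 12 | (2R,3S)-3,6,7-trimethoxy-2-Ar-chroman-4,5-diol (C4 epimers) | COc1cc(O[Si](C(C)C)(C(C)C)C(C)C)c([C@H]2Oc3cc(OC)c(OC)c(O)c3C(O)[C@@H]2OC)cc1O[Si](C(C)C)(C(C)C)C(C)C
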